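Over 20 h you want to know whether the next run can stay as planned, with 2.20 equiv of reagent and 0.33 mol% of precatalyst, or needs more catalyst. I would reckon it through one time. The equivalents count on the left-handed substrate, so the flask holds [reagent] 44.0 mM against 40.0 mM of both substrates, while in Friday's run reagent was the limiting reagent, 34.0 mM against 40.0 mM.

| flask | left-handed substrate | right-handed substrate | reagent | precatalyst | remark | time |
|---|---|---|---|---|---|---|
| Monday's | 20 mM | 20 mM | 1.1 equiv | 0.33 mol% | run made earlier |  |
| Friday's | 20 mM | 20 mM | 1.7 equiv | 0.33 mol% | run made earlier |  |
| flask | 20 mM | 20 mM | 2.20 equiv | 0.33 mol% |  | 20 h |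

- Monday's (time / h: left-handed substrate / %, right-handed substrate / %, left-handed product / %): 5.00: 47.1, 46.4, 4.1; 10.0: 38.4, 38.6, 12.9; 15.0: 33.2, 36.0, 19.8; 20.0: 31.6, 30.5, 24.9; 25.0: 27.7, 27.5, 26.1
- Friday's (time / h: left-handed substrate / %, right-handed substrate / %, left-handed product / %): 2.00: 49.0, 48.6, 3.7; 6.00: 40.4, 41.8, 9.8; 12.0: 29.8, 30.8, 22.5; 15.0: 28.6, 28.4, 27.2; 25.0: 18.5, 19.9, 34.8

(readings scatter by 1 percentage point)

- catalyst is single-handed; left-handed substrate and right-handed substrate are mirror images of each other, charged as a racemate, each of them at the stated concentration
- the numbers in the tables scatter by 1 percentage point (one standard deviation)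
- an excess is the difference of the two amounts in percent of their sum
- an excess is below zero if the other one leads

- part of the left-handed substrate and right-handed substrate charged together that has reacted at 20 h
- excess of left-handed product over right-handed product in the product at 20 h
- excess of right-handed substrate over left-handed substrate among what is left of the two at 20 h

If the rate goes with [reagent] times [substrates] with a steady factor, ln([reagent]/[substrates]) runs straight in time. At one loading of precatalyst its slope goes with the gap between the two charges. Friday's readings at 6.00 h and 25.0 h shift that logarithm by one unit in 64.7 h. Monday's run, scaled to Friday's gap, reads 58.1 h. Friday's line meets the charged ratio at 3.48 h, a lag. For the flask's narrower gap, the gap time, the hours per unit of that logarithm, becomes 97.0 h. My reckoning then gives 67.1% reacted, so I would charge the flask as planned.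

The forecast says 62% reacted (55% to 69%), below mine though its range holds mine. It gives an excess of left-handed product of 20% and an excess of right-handed substrate of 1.5%, the latter on the ground “They therefore racemise quickly relative to reaction”.

The flask gives 64.5% reacted, an excess of left-handed product of 20.8% and an excess of right-handed substrate of 0.279%.

    reagent + catalyst + left-handed substrate → catalyst + left-handed product (k = 60000 M⁻² h⁻¹)
    reagent + catalyst + right-handed substrate → catalyst + right-handed product (k = 30000 M⁻² h⁻¹)
    left-handed substrate ⇌ right-handed substrate (k = 3.00 h⁻¹)
    precatalyst → catalyst (k = 0.130 h⁻¹)
    left-handed product ⇌ right-handed product (k = 0.0230 h⁻¹)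

The flask's catalyst stood at 22.9% of its charge after 2.00 h and at 92.6% after 20.0 h. Read back from the flask's remaining reagent and substrates, with Friday's lag, the gap time is 108 h against the 97.0 h carried in. A change of loading takes a flask out of the forecast's range: the neighbour flask charged with 0.56 mol% of precatalyst stood at 76.5% reacted, above 69%. The gap time read back, divided by the ratio of loadings, gives for that neighbour 76.5%.

The readings are calculated from invented constants, noise included.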